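All runs were computed on assumed constants.

4 questions stand on this flask, and one quantity carries the reckoning.

- L, in percent of the E first charged, at 4.0 min
- the option that brings most further L ("none" if no option brings more than 2 percentage points) (theta / beta / gamma / epsilon / none)
- L present, with what was taken out counted in, in percent of the E first charged, after beta
- L present, with what was taken out counted in, in percent of the E first charged, after gamma

- Sunday's: E 10 mM; D 100 µM; temperature 40 °C; the very flask that is asked about, followed so far
- flask: E 10 mM; D 100 µM; temperature 40 °C; time 4.0 min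

- theta: at 4.0 min add D, 100% of the amount charged, then wait 4.0 min
- beta: at 4.0 min raise the temperature by 20 K, then wait 4.0 min
- gamma: at 4.0 min take out 90% of the L then present, then wait 4.0 min
- epsilon: change nothing and wait 4.0 min more

- solid, in amounts per volume of the solution: E
- L that was removed still counts
- steps thought possible: Z + D <-> L + D; Z + D <-> G + D; Z <-> J; E <-> Z
- at the start none of E is in solution
- additions bring no volume worth counting
- the earlier runs do not show what temperature does; that part of a forecast is a guess

Sunday's run (percent of the E charged)

| time / min | L / % | E / % |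
|---|---|---|
| 0.500 | 6.2 | 87.4 |
| 1.33 | 12.0 | 79.0 |
| 2.50 | 15.8 | 72.7 |
| 4.00 | 16.2 | 69.7 |

(readings scatter by 0.5 percentage points)

This flask is Sunday's flask, so the first answer is a reading: L stood at 16.2% at 4.00 min. But L is stalling. It gained 5.8 percentage points between the first two readings and 0.4 points between the last two, and E still stands at 69.7%, so solid E has not run out. D speeds a step both ways, so you read the stall as a balance of L with Z, with the solid keeping Z steady (thermodynamic control).

Then the stall is a concentration, not a percentage. Call it the L ceiling: the concentration of L at which L stops growing while solid E remains. 1.62 mM is its reading.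

So more D or more waiting should bring little. Taking L out is different: Sunday's L climbed from nothing to 15.8% in 2.50 min, less time than the wait. L should therefore regain the ceiling, and you reckon a total of 30.8%. Heating stays a guess.

The forecast says 16.3%, gamma, 18% after beta and 30.5% after gamma, reasoning “so the catalyst is not the limit”; your gamma figure is 30.8%.

The flask gives 16.5% and gamma, with 31.7% after gamma. Waiting brings 0.61 points, and adding D 0.63 points. After beta, L stands at 5.23%.

    Z + D ⇌ L + D, rate k1*[Z]*[D] forward; the back reaction follows from the equilibrium constant (K = 3.40, k = 884 M⁻¹ s⁻¹, Ea = 39.0 kJ mol⁻¹, ΔH = −52.0 kJ mol⁻¹)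
    Z + D ⇌ G + D, rate k2*[Z]*[D] forward; the back reaction follows from the equilibrium constant (K = 1.96, k = 78.2 M⁻¹ s⁻¹, Ea = 46.0 kJ mol⁻¹, ΔH = −36.0 kJ mol⁻¹)
    Z ⇌ J (K = 0.695, k = 0.0489 s⁻¹, Ea = 78.0 kJ mol⁻¹, ΔH = −10.0 kJ mol⁻¹)
    E ⇌ Z, rate k4*(cs4 - [Z]) while solid is left; crystals form when [Z] > cs4 (solubility = 0.510 mM, k = 0.174 s⁻¹)
    (constants at 40 °C)

Take the neighbour flask, with 25 mM of E and all else held. The same ceiling of 1.62 mM is 6.48% of that charge. That neighbour flask gives 6.62% at 4.00 min, with E at 87.8%, and that L is 1.66 mM.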